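**Retrosynthetic overview**
1. The chain is numbered C1' (OCH2) to C7' (CMe2). The plan rests on the trisubstituted oxirane ring (O, C2', C3'). Its C2'–C3' bond separates the coumarin ether part (benzene ring A, pyranone ring B, C1', C2') from the C3'–C7' part that carries the C5' carbinol, and the halves meet at the fully substituted C3' (methyl, C4').
2. Key disconnection: C2'–C3' and C3'–O are made in one Corey–Chaykovsky operation from aryloxyacetaldehyde 4 and dialkyl ylide 19, which is generated at C3' of chiral thiolanium salt 18. Only the C5' silyl ether is removed afterwards.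
3. Aldehyde 4 comes from phenol 1 and bromoacetal 2. The C3'–C7' chain comes from prenal 9 by Brown allylboration (sets C5'), silylation, Wacker oxidation and reduction, and it is bound to sulfur by S-alkylation through its secondary triflate.
4. The sulfide is C2-symmetric (2S,5S)-2,5-dimethylthiolane 8, made from hexane-2,5-dione with deuterium on both ring methines, so that C3'–H is the only α-C–H offered to the base.
5. Ring order: rings A and B are bought. The auxiliary thiolane ring is closed in step 5 and expelled in step 11. The oxirane, the only ring built for the target, is closed in step 11.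

Key step: step 11

Assumption: the sense of induction of the dialkyl ylide is extrapolated from the accepted steric model for 2,5-dimethylthiolanium benzylides, which calls for the (2S,5S)-sulfide; if experiment shows the opposite, the (2R,5R)-antipode is reached by the same three steps with an S-selective alcohol dehydrogenase.

**Step 1**
Reactants: 1 7-hydroxy-8-methoxycoumarin; 2 bromoacetaldehyde diethyl acetal
Product: 3 7-(2,2-diethoxyethoxy)-8-methoxy-2H-chromen-2-one
Conditions: K2CO3, KI (cat.), DMF, 100 °C
Reagents that add atoms: none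
Why: Williamson ether synthesis, in which the only free OH (the C7 phenol) is alkylated by SN2 at the primary halide, iodide catalysis offsets the sluggish β,β-dialkoxy bromide, and the lactone tolerates carbonate in dry DMF.

**Step 2**
Reactants: 3 7-(2,2-diethoxyethoxy)-8-methoxy-2H-chromen-2-one
Product: 4 [(8-methoxy-2-oxo-2H-chromen-7-yl)oxy]acetaldehyde
Conditions: 1 M aq HCl, THF, 50 °C; toluene azeotrope
Reagents that add atoms: water, O
Why: Acid-catalysed acetal hydrolysis in dilute aqueous medium, which lactone and aryl ethers tolerate and which stays far from the hot anhydrous acid needed for cyclodehydration onto C6, with azeotropic drying to remove the hydrate before the ylide step.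

**Step 3**
Reactants: 5 hexane-2,5-dione
Product: 6 (2R,5R)-(2,5-D2)hexane-2,5-diol
Conditions: alcohol dehydrogenase from Lactobacillus brevis, NADP+ (cat.), MgCl2, (CD3)2CDOD (excess), phosphate buffer pH 7, 30 °C
Reagents that add atoms: 2-propanol-d8, [2H]OC([2H])(C([2H])([2H])[2H])C([2H])([2H])[2H]
Why: Biocatalytic asymmetric ketone reduction with substrate-coupled cofactor recycling, in which the R-selective enzyme passes the carbinol deuteride of the co-substrate through the cofactor to the same face of both carbonyls, setting both centres as R and installing both C–D bonds.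

**Step 4**
Reactants: 6 (2R,5R)-(2,5-D2)hexane-2,5-diol
Product: 7 (2R,5R)-(2,5-D2)hexane-2,5-diyl dimethanesulfonate
Conditions: MsCl, Et3N, CH2Cl2, 0 °C
Reagents that add atoms: methanesulfonyl chloride, CS(=O)(=O)Cl
Why: Sulfonate ester formation takes place at oxygen and leaves both stereocentres untouched.

**Step 5**
Reactants: 7 (2R,5R)-(2,5-D2)hexane-2,5-diyl dimethanesulfonate
Product: 8 (2S,5S)-2,5-dimethyl(2,5-D2)thiolane
Conditions: Na2S·9H2O, EtOH, rt to 40 °C; pentane extraction, distillation
Reagents that add atoms: sodium sulfide, [Na+].[Na+].[S-2]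
Why: Double SN2 displacement by sulfide (intermolecular, then 5-exo-tet) inverts both centres and gives the C2-symmetric (2S,5S)-thiolane with deuterium on the two ring methines.

**Step 6**
Reactants: 9 3-methylbut-2-enal (prenal); 10 (+)-B-allyldiisopinocampheylborane of the (−)-α-pinene series (commercial pentane solution)
Product: 12 (4R)-6-methylhepta-1,5-dien-4-ol, via borinate ester 11 (not isolated)
Conditions: Et2O, −78 °C; then 3 M NaOH, 30 % H2O2, 0 °C to rt
Reagents that add atoms: none
Why: Brown asymmetric allylboration through a closed chair transition state, in which the isopinocampheyl ligands of the (−)-α-pinene series deliver allyl to the Re face of the enal and set the future C5' as R, with oxidative work-up cleaving the borinate.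

**Step 7**
Reactants: 12 (4R)-6-methylhepta-1,5-dien-4-ol
Product: 13 (4R)-4-(tert-butyldimethylsilyloxy)-6-methylhepta-1,5-diene
Conditions: TBSCl, imidazole, DMF, rt
Reagents that add atoms: tert-butyldimethylsilyl chloride, CC(C)(C)[Si](C)(C)Cl
Why: Imidazole-promoted silyl ether formation masks the C5' hydroxyl against Tf2O and strong base and is removable by fluoride in the presence of the oxirane.

**Step 8**
Reactants: 13 (4R)-4-(tert-butyldimethylsilyloxy)-6-methylhepta-1,5-diene
Product: 14 (4R)-4-(tert-butyldimethylsilyloxy)-6-methylhept-5-en-2-one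
Conditions: PdCl2 (10 mol %), CuCl (co-catalyst), O2 (1 atm), DMF/H2O 7:1, rt
Reagents that add atoms: water, O
Why: Wacker–Tsuji oxidation, in which divalent palladium binds the monosubstituted alkene in preference to the trisubstituted one and Markovnikov hydroxypalladation followed by β-hydride elimination gives the methyl ketone without touching C5'.

**Step 9**
Reactants: 14 (4R)-4-(tert-butyldimethylsilyloxy)-6-methylhept-5-en-2-one
Product: 15 (2RS,4R)-4-(tert-butyldimethylsilyloxy)-6-methylhept-5-en-2-ol
Conditions: NaBH4, MeOH, 0 °C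
Reagents that add atoms: none
Why: Borohydride 1,2-reduction gives the carbinol (future C3') as an epimer mixture, which is accepted because this centre is erased when the ylide is formed.

**Step 10**
Reactants: 15 (2RS,4R)-4-(tert-butyldimethylsilyloxy)-6-methylhept-5-en-2-ol; 8 (2S,5S)-2,5-dimethyl(2,5-D2)thiolane
Product: 18 (2S,5S)-1-[(2RS,4R)-4-(tert-butyldimethylsilyloxy)-6-methylhept-5-en-2-yl]-2,5-dimethyl(2,5-D2)thiolan-1-ium tetrafluoroborate, via secondary triflate 16 (not isolated), via thiolanium triflate 17 (not isolated)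
Conditions: Tf2O, 2,6-di-tert-butyl-4-methylpyridine, CH2Cl2, −78 °C; 8 (1.5 equiv), −78 to 0 °C; wash with aq NaBF4; trituration with pentane
Reagents that add atoms: trifluoromethanesulfonic anhydride, O=S(=O)(OS(=O)(=O)C(F)(F)F)C(F)(F)F (atoms in 16 and 17 only); sodium tetrafluoroborate, [Na+].F[B-](F)(F)F
Why: Sulfonium salt formation by SN2 S-alkylation, in which the triflate made in situ is reactive enough for the hindered dialkyl sulfide below 0 °C, the non-nucleophilic base limits elimination, the two lone pairs of C2-symmetric 8 are equivalent so that sulfur is no stereocentre, and NaBF4 exchanges the counter-ion.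

**Step 11**
Reactants: 18 (2S,5S)-1-[(2RS,4R)-4-(tert-butyldimethylsilyloxy)-6-methylhept-5-en-2-yl]-2,5-dimethyl(2,5-D2)thiolan-1-ium tetrafluoroborate; 4 [(8-methoxy-2-oxo-2H-chromen-7-yl)oxy]acetaldehyde
Product: 21 7-{[(2R,3R)-3-[(2R)-2-(tert-butyldimethylsilyloxy)-4-methylpent-3-en-1-yl]-3-methyloxiran-2-yl]methoxy}-8-methoxy-2H-chromen-2-one, via sulfonium ylide 19 (not isolated), via betaine 20 (not isolated)
Conditions: 18 (1.2 equiv), LiN(iPr)2 (1.1 equiv), THF, −78 °C, 10 min; then 4 (1.0 equiv) in THF, −78 to −20 °C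
Reagents that add atoms: none
Why: Proposed new method: LiN(iPr)2 removes C3'–H, the only α-C–H left in 18 because both ring methines carry deuterium and are held back by a primary kinetic isotope effect, and the non-stabilised dialkyl ylide 19 adds through C3' to the aldehyde carbon of 4 to form C2'–C3' in a fast, irreversible step. Rotation of betaine 20 places O− anti-periplanar to S+, and a 3-exo-tet SN2 displacement of thiolane 8 with inversion at C3' forms C3'–O and closes the oxirane. The closest known reaction types are Corey–Chaykovsky epoxidations of enolisable aldehydes and ketones with diphenylsulfonium isopropylide and asymmetric epoxidations with 2,5-dimethylthiolanium benzylides, whereas an unsymmetrical dialkyl ylide on a chiral sulfide is without precedent. C3' is controlled by the sulfide: the carbanion plane contains the sulfur lone-pair axis, the larger β-branched C4' arm should point away from the ring with the methyl over it, and the ring methyl cis to C3' shields one face, so the (2S,5S)-thiolane exposes the face that gives 3'S in 20 and 3'R after inversion. C2' is fixed in the same kinetically controlled addition, in which C1' takes the position next to the small methyl rather than next to C4', giving the (2'R,3'S)-betaine and hence C1' trans to C4'. The step needs site-selective deprotonation (secured by the C–D bonds), methyl versus C4' discrimination (secured only by the branching at C5', the weakest point), and aldehyde addition in preference to enolisation or attack on the lactone and its C3=C4 bond (secured by the far higher electrophilicity of the unhindered aldehyde at −78 °C and by keeping the base substoichiometric to 18), while C5' is a spectator.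

**Step 12**
Reactants: 21 7-{[(2R,3R)-3-[(2R)-2-(tert-butyldimethylsilyloxy)-4-methylpent-3-en-1-yl]-3-methyloxiran-2-yl]methoxy}-8-methoxy-2H-chromen-2-one
Product: 22 7-{[(2R,3R)-3-[(2R)-2-hydroxy-4-methylpent-3-en-1-yl]-3-methyloxiran-2-yl]methoxy}-8-methoxy-2H-chromen-2-one (target)
Conditions: Bu4NF, AcOH (1:1), THF, 0 °C to rt
Reagents that add atoms: none
Why: Fluoride-mediated desilylation, with acetic acid buffering so that no free alkoxide attacks the oxirane or the lactone and no stereocentre is touched.

**Compound list**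
1 | 7-hydroxy-8-methoxycoumarin | COc1c(O)ccc2ccc(=O)oc12 | starting material
2 | bromoacetaldehyde diethyl acetal | CCOC(CBr)OCC | starting material
3 | 7-(2,2-diethoxyethoxy)-8-methoxy-2H-chromen-2-one | COc1c(OCC(OCC)OCC)ccc2ccc(=O)oc12 | intermediate
4 | [(8-methoxy-2-oxo-2H-chromen-7-yl)oxy]acetaldehyde | COc1c(OCC=O)ccc2ccc(=O)oc12 | intermediate
5 | hexane-2,5-dione | CC(=O)CCC(C)=O | starting material
6 | (2R,5R)-(2,5-D2)hexane-2,5-diol | C[C@@]([2H])(O)CC[C@@]([2H])(C)O | intermediate
7 | (2R,5R)-(2,5-D2)hexane-2,5-diyl dimethanesulfonate | C[C@@]([2H])(OS(C)(=O)=O)CC[C@@]([2H])(C)OS(C)(=O)=O | intermediate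
8 | (2S,5S)-2,5-dimethyl(2,5-D2)thiolane | C[C@@]1([2H])CC[C@]([2H])(C)S1 | intermediate
9 | 3-methylbut-2-enal | CC(C)=CC=O | starting material
10 | (+)-B-allyldiisopinocampheylborane, (−)-α-pinene series | C=CCB([C@H]1C[C@H]2C[C@@H]([C@@H]1C)C2(C)C)[C@H]1C[C@H]2C[C@@H]([C@@H]1C)C2(C)C | starting material
11 | (4R)-6-methylhepta-1,5-dien-4-yl diisopinocampheylborinate | C=CC[C@@H](OB([C@H]1C[C@H]2C[C@@H]([C@@H]1C)C2(C)C)[C@H]1C[C@H]2C[C@@H]([C@@H]1C)C2(C)C)C=C(C)C | intermediate
12 | (4R)-6-methylhepta-1,5-dien-4-ol | C=CC[C@@H](O)C=C(C)C | intermediate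
13 | (4R)-4-(tert-butyldimethylsilyloxy)-6-methylhepta-1,5-diene | C=CC[C@@H](O[Si](C)(C)C(C)(C)C)C=C(C)C | intermediate
14 | (4R)-4-(tert-butyldimethylsilyloxy)-6-methylhept-5-en-2-one | CC(=O)C[C@@H](O[Si](C)(C)C(C)(C)C)C=C(C)C | intermediate
15 | (2RS,4R)-4-(tert-butyldimethylsilyloxy)-6-methylhept-5-en-2-ol | CC(O)C[C@@H](O[Si](C)(C)C(C)(C)C)C=C(C)C | intermediate
16 | (2RS,4R)-4-(tert-butyldimethylsilyloxy)-6-methylhept-5-en-2-yl trifluoromethanesulfonate | CC(OS(=O)(=O)C(F)(F)F)C[C@@H](O[Si](C)(C)C(C)(C)C)C=C(C)C | intermediate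
17 | (2S,5S)-1-[(2RS,4R)-4-(tert-butyldimethylsilyloxy)-6-methylhept-5-en-2-yl]-2,5-dimethyl(2,5-D2)thiolan-1-ium trifluoromethanesulfonate | C[C@@]1([2H])CC[C@]([2H])(C)[S+]1C(C)C[C@@H](O[Si](C)(C)C(C)(C)C)C=C(C)C.[O-]S(=O)(=O)C(F)(F)F | intermediate
18 | (2S,5S)-1-[(2RS,4R)-4-(tert-butyldimethylsilyloxy)-6-methylhept-5-en-2-yl]-2,5-dimethyl(2,5-D2)thiolan-1-ium tetrafluoroborate | C[C@@]1([2H])CC[C@]([2H])(C)[S+]1C(C)C[C@@H](O[Si](C)(C)C(C)(C)C)C=C(C)C.F[B-](F)(F)F | intermediate
19 | (4R)-4-(tert-butyldimethylsilyloxy)-2-[(2S,5S)-2,5-dimethyl(2,5-D2)thiolan-1-ium-1-yl]-6-methylhept-5-en-2-ide (C3' ylide) | C[C@@]1([2H])CC[C@]([2H])(C)[S+]1[C-](C)C[C@@H](O[Si](C)(C)C(C)(C)C)C=C(C)C | intermediate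
20 | (2R,3S,5R)-5-(tert-butyldimethylsilyloxy)-3-[(2S,5S)-2,5-dimethyl(2,5-D2)thiolan-1-ium-1-yl]-1-[(8-methoxy-2-oxo-2H-chromen-7-yl)oxy]-3,7-dimethyloct-6-en-2-olate (betaine) | COc1c(OC[C@@H]([O-])[C@@](C)([S+]3[C@@]([2H])(C)CC[C@]3([2H])C)C[C@@H](O[Si](C)(C)C(C)(C)C)C=C(C)C)ccc2ccc(=O)oc12 | intermediate
21 | 7-{[(2R,3R)-3-[(2R)-2-(tert-butyldimethylsilyloxy)-4-methylpent-3-en-1-yl]-3-methyloxiran-2-yl]methoxy}-8-methoxy-2H-chromen-2-one | COc1c(OC[C@H]2O[C@]2(C)C[C@@H](O[Si](C)(C)C(C)(C)C)C=C(C)C)ccc2ccc(=O)oc12 | intermediate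
22 | 7-{[(2R,3R)-3-[(2R)-2-hydroxy-4-methylpent-3-en-1-yl]-3-methyloxiran-2-yl]methoxy}-8-methoxy-2H-chromen-2-one | COc1c(OC[C@H]2O[C@]2(C)C[C@@H](O)C=C(C)C)ccc2ccc(=O)oc12 | target

**Total step count:** 12
**Longest linear sequence:** 7 steps (steps 6 to 12, from prenal 9)

**Steps most likely to fail**

1. Step 11 (the labelled step).
   - What may go wrong: metalation of a ring C–D position despite the isotope effect, α',β-elimination of the ylide before the aldehyde arrives, proton transfer from the enolisable aldehyde, and weak methyl/C4' differentiation that erodes both the facial and the cis/trans selectivity.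
   - Fallback: known chemistry, setting out from ketone 14 and phenol 1 and returning at 21.
   - Horner–Wadsworth–Emmons olefination of 14 with triethyl phosphonoacetate and NaH in THF gives, after removal of the Z isomer, ethyl (2E,5R)-5-(tert-butyldimethylsilyloxy)-3,7-dimethylocta-2,6-dienoate F1.
   - iBu2AlH in CH2Cl2 at −78 °C reduces it to (2E,5R)-5-(tert-butyldimethylsilyloxy)-3,7-dimethylocta-2,6-dien-1-ol F2.
   - Sharpless asymmetric epoxidation with Ti(OiPr)4, D-(−)-diethyl tartrate and t-BuOOH over 4 Å sieves at −20 °C touches only the allylic-alcohol alkene and sets 2'R,3'R in {(2R,3R)-3-[(2R)-2-(tert-butyldimethylsilyloxy)-4-methylpent-3-en-1-yl]-3-methyloxiran-2-yl}methanol F3.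
   - Mitsunobu etherification of F3 with 1 (PPh3, diisopropyl azodicarboxylate, THF) forms the aryl ether at C1' without touching a stereocentre and gives 21.

2. Step 10.
   - What may go wrong: elimination of the secondary triflate outpaces the slow attack of the hindered sulfide, or traces of acid strip the allylic silyl ether.
   - Fallback: it sets out from alcohol 15 and dimesylate 7 and returns at 18. The C3'–S bond is made with a strong sulfur nucleophile and the thiolane ring is closed last.
   - Mitsunobu displacement of 15 with thioacetic acid gives S-[(2RS,4R)-4-(tert-butyldimethylsilyloxy)-6-methylhept-5-en-2-yl] ethanethioate F4.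
   - K2CO3 in degassed MeOH frees (2RS,4R)-4-(tert-butyldimethylsilyloxy)-6-methylhept-5-ene-2-thiol F5.
   - Its sodium thiolate (NaH, DMF), added slowly to an excess of 7, displaces one mesylate with inversion to give (2R,5S)-5-{[(2RS,4R)-4-(tert-butyldimethylsilyloxy)-6-methylhept-5-en-2-yl]sulfanyl}(2,5-D2)hexan-2-yl methanesulfonate F6.
   - Warming in MeCN lets the sulfide displace the second mesylate (5-exo-tet, inversion) to give (2S,5S)-1-[(2RS,4R)-4-(tert-butyldimethylsilyloxy)-6-methylhept-5-en-2-yl]-2,5-dimethyl(2,5-D2)thiolan-1-ium methanesulfonate F7, which aqueous NaBF4 converts into 18.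

3. Step 8.
   - What may go wrong: acid released by the PdCl2/CuCl system causes loss of the silyl ether or β-elimination of the silyloxy group from the product towards a conjugated dienone, or palladium induces allylic transposition across C5'–C7'.
   - Fallback: it sets out from diene 13 and returns at alcohol 15, bypassing 14. Markovnikov hydration replaces the oxidation/reduction pair.
   - Hg(OAc)2 in THF/H2O attacks the monosubstituted alkene faster than the trisubstituted, inductively deactivated one and gives [(4R)-4-(tert-butyldimethylsilyloxy)-2-hydroxy-6-methylhept-5-en-1-yl]mercury acetate F8.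
   - Demercuration with NaBH4/NaOH then gives 15.

**Further compounds**
F1 | step 11 | ethyl (2E,5R)-5-(tert-butyldimethylsilyloxy)-3,7-dimethylocta-2,6-dienoate | CCOC(=O)/C=C(\C)C[C@@H](O[Si](C)(C)C(C)(C)C)C=C(C)C
F2 | step 11 | (2E,5R)-5-(tert-butyldimethylsilyloxy)-3,7-dimethylocta-2,6-dien-1-ol | OC/C=C(\C)C[C@@H](O[Si](C)(C)C(C)(C)C)C=C(C)C
F3 | step 11 | {(2R,3R)-3-[(2R)-2-(tert-butyldimethylsilyloxy)-4-methylpent-3-en-1-yl]-3-methyloxiran-2-yl}methanol | OC[C@H]1O[C@]1(C)C[C@@H](O[Si](C)(C)C(C)(C)C)C=C(C)C
F4 | step 10 | S-[(2RS,4R)-4-(tert-butyldimethylsilyloxy)-6-methylhept-5-en-2-yl] ethanethioate | CC(=O)SC(C)C[C@@H](O[Si](C)(C)C(C)(C)C)C=C(C)C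
F5 | step 10 | (2RS,4R)-4-(tert-butyldimethylsilyloxy)-6-methylhept-5-ene-2-thiol | CC(S)C[C@@H](O[Si](C)(C)C(C)(C)C)C=C(C)C
F6 | step 10 | (2R,5S)-5-{[(2RS,4R)-4-(tert-butyldimethylsilyloxy)-6-methylhept-5-en-2-yl]sulfanyl}(2,5-D2)hexan-2-yl methanesulfonate | CC(S[C@@]([2H])(C)CC[C@@]([2H])(C)OS(C)(=O)=O)C[C@@H](O[Si](C)(C)C(C)(C)C)C=C(C)C
F7 | step 10 | (2S,5S)-1-[(2RS,4R)-4-(tert-butyldimethylsilyloxy)-6-methylhept-5-en-2-yl]-2,5-dimethyl(2,5-D2)thiolan-1-ium methanesulfonate | C[C@@]1([2H])CC[C@]([2H])(C)[S+]1C(C)C[C@@H](O[Si](C)(C)C(C)(C)C)C=C(C)C.CS(=O)(=O)[O-]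
F8 | step 8 | [(4R)-4-(tert-butyldimethylsilyloxy)-2-hydroxy-6-methylhept-5-en-1-yl]mercury acetate | CC(=O)O[Hg]CC(O)C[C@@H](O[Si](C)(C)C(C)(C)C)C=C(C)C
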